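Does a larger substrate charge give more target at the end of 6.0 d, with the coupling partner charge held at 0.240 M?

in all of them: coupling partner 0.240 M; time 6.0 d

| run | substrate |
|---|---|
| gamma | 0.20 M |
| beta | 0.30 M |
| eta | 0.50 M |
| alpha | 0.60 M |

    substrate → intermediate A (k1 = 0.0408 h⁻¹)
    intermediate A → intermediate B (k2 = 0.0795 h⁻¹)
    intermediate B ⇌ intermediate C (K3 = 0.90, k3 = 0.00335 h⁻¹)
    intermediate C ⇌ intermediate D (K4 = 0.215, k4 = 0.284 h⁻¹)
    coupling partner + intermediate B ⇌ target (K5 = 12 L mol⁻¹, k5 = 1.60 L mol⁻¹ h⁻¹)
    substrate + target → side product (k6 = 0.321 L mol⁻¹ h⁻¹)

* [target] at the end for gamma, beta, eta, alpha, in this order
* the course of these numbers from the first flask to the last (falls, then rises / rises, then falls / hardly changes / falls all the way / rises all the way)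

- in percentages every species weighs as the substrate in it: one side product counts as two
- "hardly changes" means that all values lie within two and a half points (for a concentration: within two and a half percent of the largest)
- run time (gamma): 6.0 d

I reckon with one number: the equilibrium constant of the coupling step times c(coupling partner), which is the ratio c(target)/c(intermediate B) once that step has relaxed, a pre-equilibrium in the usual term. The forward half-life of intermediate B by the coupling step, 0.075 d in gamma, is far shorter than the run, so I trust the ratio. At the partner charge it stands at 2.88, and this is the holding number, whose common logarithm is 0.459; each power of ten lost in partner takes a power of ten off it.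

Two chemists dispute the row. The first counts the pool of intermediate B and target: from gamma to alpha the charge grows by a factor 3.00, or 0.477 in logarithms, and at the charged holding number a share 0.742 of the pool is target, so she expects a rise from flask to flask. The second answers that substrate destroys target and that the partner inside a destroyed target stays in the side product, so the holding number falls as the flask proceeds. The half-life of target by this side step alone, with substrate as charged, is 0.45 d in gamma, shorter than the run, and with alpha's substrate as charged it is 0.150 d.

My own reckoning gives the terms of the dispute, though no row. Supposing that the pool grows in step with the charge, and setting alpha against gamma with its partner at the charge, alpha's larger pool is cancelled if the share falls to 0.247, which means a holding number of 0.329, logarithm −0.483, or a free partner down to 11.4% of its charge. Burning the whole partner charge through the side step costs 0.480 M of substrate, less than alpha's 0.60 M, so alpha can pay for that fall, and I side with the second chemist that the row need not keep rising; how far the partner really falls needs the race between the steps, which I do not carry through by hand.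

The forecast, the second chemist's number, gives 0.069 M, 0.08 M, 0.076 M and 0.065 M, a row that rises, then falls, on the ground that “More substrate helps at first, then partner loss dominates.”

The flasks give 0.0744 M, 0.0866 M, 0.0839 M and 0.0743 M, a row that rises, then falls, so the forecast stands within the tolerance. The row turns at a substrate charge of 0.38 M, so the first chemist's rise is right from gamma to beta, whose charge lies below the turn. Gamma ends with 56% of its partner, which brings the holding number to 1.61, and its c(target)/c(intermediate B) reads 1.61. Alpha ends with 13% of its partner, which brings the holding number to 0.386, logarithm −0.413, and its c(target)/c(intermediate B) reads 0.388.

(Its constants were chosen freely.)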